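This closed, stirred vessel takes in its X through the gas while its G dies, and before the next charge you must choose which change is worth making.

D 0.20 M; J 67 mM (held); G 2.8 mM; time 50 min

    J ⇌ X, rate k1*(csat - [X]) (k1 = 0.117 /min, csat = 67 mM)
    D + X + G → G + Z (k2 = 60.2 /M²/min)
    2 G → Q (k3 = 10.3 /M/min)
    2 D → E (k4 = 0.00680 /M/min)

- in percentages every species weighs as the D in it: one E counts as two
- for a step with 2 of a species take k times the square, and two of it per event
- at the start none of X is dissolved
- run time (flask): 50 min

- Thursday's: doubling the saturation concentration of J, all else as stated
- Tuesday's: doubling the amount of G, all else as stated
- Saturday's: doubling the transfer coefficient of step 1, all else as stated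

1. the Z standing at 50 min, as a percentage of the D charged
2. concentration of X in solution at 25 min, in percent of saturation
3. the change that raises the amount of Z at 50 min, in percent of the D charged most ("none" if none brings more than 2 percentage points) (Thursday's / Tuesday's / Saturday's / none)
4. amount of Z at 50 min, in percent of the D charged, after Saturday's

G is charged in a smaller amount than D or than the X the solution can hold, so write its balance first. Step 3 removes G, and step 2 gives back the G it takes, so step 2 nets zero on G and X and D drop out of the balance. The fraction of the G charge standing is one over one plus time divided by its first half-life, 17.3 min, which leaves 25.7% at 50 min. Summed over the run, that G is worth 23.5 min of the full charge. Multiplied by the pace of step 2 at full G, this gives the reach, 26.6%: the fraction of the D charge that would stand as Z if D stayed at its charge and X at saturation.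

I rank the changes by the reach. Thursday's takes it to 53.1%, and Tuesday's to 37.4%, less than Thursday's because the doubled G dies faster. Saturday's leaves the reach where it stands and shortens the rise of X, 8.55 min, which is half of that half-life of G. By hand I go no further: y lies below the reach, and I would charge Thursday's.

The forecast named Thursday's, with 15.5% for y, 85.5% for sat and 18.4% for yb, and said: “Doubling G is partly wasted, because the catalyst dies faster and X is depleted more, so the gain is smaller.”

The flask gives y 15.5%, sat 85.6%, yb 18.3% and best Thursday's, with gains of 13 percentage points, 4 points and 2.8 points for Thursday's, Tuesday's and Saturday's. At 5.00 min, X stood at 41.6% of saturation with 77.6% of the G charge left. So y is 58.4% of the reach, and Saturday's yb, under the same reach, is 68.8% of it.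

In the neighbour flask, charged with 7.0 × 10⁻⁴ M of G, a quarter of the first flask's charge, the reach is 10.6%, and the first flask's share of it gives 6.20%. Computed, the neighbour flask gives 7.32%, more than that and still below its reach.

The numbers of this flask were set for the occasion; the flask was simulated.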